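**Retrosynthetic overview**

- Agelasidine C ⇒ sulfur alkylation of 2-guanidinoethanesulfinate (one step from hypotaurine) by the C20 allylic bromide.
- C20 chain ⇒ B-alkyl Suzuki–Miyaura coupling at C2'–C3' between the 9-BBN adduct of the 1-vinylcyclohexene and a (2E,6E)-alkenyl iodide (five steps from geranyl acetate).
- Vinylcyclohexene ⇒ shift of the ring alkene from C3=C4 to C2=C3 with loss of O4 (Saegusa, Luche, acetate, palladium/hydride), after Wittig methylenation of the ring aldehyde (C1', C2').
- Ring ⇒ catalytic enantioselective Diels–Alder reaction of tiglic aldehyde with (E)-2-silyloxypenta-1,3-diene, forming C1–C2 and C5–C6 and closing the only ring (the cyclohexene).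
- Feature used: quaternary C1 and methine C6 of the cyclohexene carry cis methyls with chain carbon C1' trans to the C6 methyl, which is what suprafacial addition across E-tiglic aldehyde delivers.

Key step: step 2

**Numbering and assumptions**

- Ring atoms are numbered as in the target (C1 quaternary, C2=C3, C6 methine; chain C1'–C9' outward from the ring). Compound names use their own IUPAC numbering.
- Sense of induction: the formyl C–H···O binding model (s-trans enal on boron, one face covered by the C-phenyl group cis to it) predicts attack on the Re face of the enal α-carbon with the catalyst from (S)-diphenylprolinol, which gives (1S,6R). Should the adduct prove antipodal, the catalyst from (R)-diphenylprolinol is used instead.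
- Transient centres: the adduct is drawn as the formyl-endo isomer at C2 and the allylic alcohol as the C4 epimer from axial hydride delivery. Both centres are erased (steps 4 and 7), so their epimers are carried along.
- The target is drawn as the neutral guanidine; the last step forms the hydrobromide, which is neutralised in the work-up.

**Route**

Step 1
Reactants: 1 (E)-pent-3-en-2-one
Product: 2 tert-butyldimethyl{[(3E)-penta-1,3-dien-2-yl]oxy}silane
Conditions: TBSOTf, Et3N, Et2O, 0 °C → rt
Reagents that add atoms: tert-butyldimethylsilyl triflate, CC(C)(C)[Si](C)(C)OS(=O)(=O)C(F)(F)F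
Why: Soft enolisation with a silyl triflate and a tertiary amine removes a proton from the acetyl methyl group and traps the cross-conjugated dienolate on oxygen (silyl enol ether formation), leaving the E alkene untouched.

Step 2
Reactants: 3 tiglic aldehyde, (E)-2-methylbut-2-enal; 2 tert-butyldimethyl{[(3E)-penta-1,3-dien-2-yl]oxy}silane
Product: 4 (1S,2R,6R)-4-[(tert-butyldimethylsilyl)oxy]-1,2,6-trimethylcyclohex-3-ene-1-carbaldehyde
Conditions: [C24H25BNO][N(SO2CF3)2] (20 mol%; the B-o-tolyl oxazaborolidine of (S)-α,α-diphenylprolinol, made with (o-TolBO)3 and protonated by HN(SO2CF3)2), 2 (1.5 equiv), CH2Cl2, −78 → −20 °C; Et3N quench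
Reagents that add atoms: none
Why: The formyl oxygen of 3 binds the boron of the oxazaborolidinium, which lowers the LUMO of the s-trans enal, and diene 2 adds suprafacially in a concerted, asynchronous [4+2] cycloaddition of the kind established for chiral oxazaborolidinium-catalysed Diels–Alder reactions of α-substituted enals and of 2-silyloxy dienes. The cyclohexene closes by intermolecular [4+2] union, C1–C2 and C5–C6 forming in one event. C1 and C6 are set relative to each other by the E geometry of the dienophile (cis methyls, formyl carbon trans to the C6 methyl) and in the absolute sense by the catalyst, which covers one face of the bound enal so that the diene attacks the Re face of the α-carbon. C2 follows from the formyl-endo transition state and is erased in step 4. The step needs regioselectivity, secured by the matched 2-silyloxy and 4-methyl groups of the diene, which put the largest HOMO coefficient on the CH2 terminus so that it bonds to the enal β-carbon; and it needs enantioface selectivity, supplied by the catalyst, while endo/exo selectivity is not required.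

Step 3
Reactants: 4 (1S,2R,6R)-4-[(tert-butyldimethylsilyl)oxy]-1,2,6-trimethylcyclohex-3-ene-1-carbaldehyde
Product: 5 tert-butyl{[(3R,4S,5R)-4-ethenyl-3,4,5-trimethylcyclohex-1-en-1-yl]oxy}dimethylsilane
Conditions: Ph3PCH3Br, KHMDS, THF, 0 °C; then 4, 0 °C → rt
Reagents that add atoms: methyltriphenylphosphonium bromide, C[P+](c1ccccc1)(c1ccccc1)c1ccccc1.[Br-]
Why: Wittig methylenation with the small salt-free ylide reaches a neopentyl-type, non-enolisable aldehyde; it is done before the enone is unmasked so that no second carbonyl competes, and it leaves the silyl enol ether and the stereocentres untouched.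

Step 4
Reactants: 5 tert-butyl{[(3R,4S,5R)-4-ethenyl-3,4,5-trimethylcyclohex-1-en-1-yl]oxy}dimethylsilane
Product: 6 (4S,5R)-4-ethenyl-3,4,5-trimethylcyclohex-2-en-1-one
Conditions: Pd(OAc)2 (1.05 equiv), MeCN, rt → 40 °C
Reagents that add atoms: none
Why: In the Saegusa–Ito oxidation the silyl enol ether passes its enolate to divalent palladium at C3 and syn β-hydride loss from C2 gives the C2=C3 enone regiospecifically, erasing the C2 centre so that both C2 epimers of 5 converge.

Step 5
Reactants: 6 (4S,5R)-4-ethenyl-3,4,5-trimethylcyclohex-2-en-1-one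
Product: 7 (1S,4S,5R)-4-ethenyl-3,4,5-trimethylcyclohex-2-en-1-ol
Conditions: NaBH4, CeCl3·7H2O, MeOH, −20 → 0 °C
Reagents that add atoms: none
Why: Luche 1,2-reduction gives the allylic alcohol without conjugate reduction; the new carbinol centre at C4 (axial hydride delivery expected, hydroxyl cis to the C6 methyl) is removed in step 7, so its epimers are used together.

Step 6
Reactants: 7 (1S,4S,5R)-4-ethenyl-3,4,5-trimethylcyclohex-2-en-1-ol
Product: 8 (1S,4S,5R)-4-ethenyl-3,4,5-trimethylcyclohex-2-en-1-yl acetate
Conditions: Ac2O, Et3N, DMAP (cat.), CH2Cl2, 0 °C → rt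
Reagents that add atoms: acetic anhydride, CC(=O)OC(C)=O
Why: DMAP-catalysed acylation turns the secondary allylic alcohol into a leaving group that zerovalent palladium can ionise.

Step 7
Reactants: 8 (1S,4S,5R)-4-ethenyl-3,4,5-trimethylcyclohex-2-en-1-yl acetate
Product: 9 (5R,6S)-6-ethenyl-1,5,6-trimethylcyclohex-1-ene
Conditions: Pd(PPh3)4 (5 mol%), THF, rt; then LiBHEt3 (2 equiv), 0 °C → rt; pentane work-up (volatile product)
Reagents that add atoms: none
Why: In this palladium-catalysed reductive displacement of an allylic acetate (Tsuji–Trost-type ionisation, then hydride capture) the allyl complex spans C2–C4 and hydride from LiBHEt3 goes to the less hindered secondary terminus C4, so the trisubstituted C2=C3 alkene stays next to the quaternary carbon and no retained stereocentre is touched.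

Step 8
Reactants: 10 geranyl acetate, (2E)-3,7-dimethylocta-2,6-dien-1-yl acetate
Product: 11 (2E)-5-(3,3-dimethyloxiran-2-yl)-3-methylpent-2-en-1-yl acetate
Conditions: mCPBA (1.05 equiv), NaHCO3, CH2Cl2, 0 °C
Reagents that add atoms: 3-chloroperbenzoic acid, OOC(=O)c1cccc(Cl)c1
Why: Prilezhaev epoxidation selects the electron-rich 6,7-alkene because the 2,3-alkene is deactivated by the allylic acetate; the oxirane centre forms racemic and is destroyed in step 9.

Step 9
Reactants: 11 (2E)-5-(3,3-dimethyloxiran-2-yl)-3-methylpent-2-en-1-yl acetate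
Product: 12 (2E)-3-methyl-6-oxohex-2-en-1-yl acetate
Conditions: H5IO6, THF/H2O, 0 °C
Reagents that add atoms: none
Why: Periodic acid opens the epoxide to the glycol and cleaves it in the same flask (Malaprade-type cleavage), excising the isopropylidene carbon as acetone and leaving the 2E alkene and the acetate intact.

Step 10
Reactants: 12 (2E)-3-methyl-6-oxohex-2-en-1-yl acetate
Product: 15 (2E)-3-methylhept-2-en-6-yn-1-ol, via enyne acetate 13 (not isolated), via hydroxy aldehyde 14 (not isolated)
Conditions: dimethyl (1-diazo-2-oxopropyl)phosphonate, K2CO3, MeOH, 0 °C → rt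
Reagents that add atoms: dimethyl (1-diazo-2-oxopropyl)phosphonate, COP(=O)(OC)C(=[N+]=[N-])C(C)=O
Why: Ohira–Bestmann (Seyferth–Gilbert) homologation turns the aldehyde into the terminal alkyne and the same methanolic carbonate removes the acetate by transesterification, the two events converging on the enynol whichever comes first.

Step 11
Reactants: 15 (2E)-3-methylhept-2-en-6-yn-1-ol
Product: 17 (2E)-3-methyloct-2-en-6-yn-1-ol, via dilithio alkoxide acetylide 16 (not isolated)
Conditions: n-BuLi (2.1 equiv), THF, −78 → 0 °C; MeI (1.05 equiv), −78 °C → rt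
Reagents that add atoms: iodomethane, CI
Why: Double deprotonation gives the alkoxide–acetylide dianion, and only its carbon end is alkylated by iodomethane in THF (acetylide alkylation), the lithium alkoxide being too weak a nucleophile there.

Step 12
Reactants: 17 (2E)-3-methyloct-2-en-6-yn-1-ol
Product: 19 (2E,6E)-7-iodo-3-methylocta-2,6-dien-1-ol, via alkenylzirconocene 18 (not isolated)
Conditions: Cp2Zr(H)Cl (3 equiv), THF, rt → 50 °C; then I2, 0 °C
Reagents that add atoms: iodine, II
Why: Schwartz hydrozirconation adds H and Zr syn across the alkyne and, after equilibration with excess reagent, places zirconium on the methyl-bearing carbon; iodinolysis with retention then fixes the 6E alkenyl iodide, one equivalent of reagent being consumed by the hydroxyl group.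

Step 13
Reactants: 9 (5R,6S)-6-ethenyl-1,5,6-trimethylcyclohex-1-ene; 19 (2E,6E)-7-iodo-3-methylocta-2,6-dien-1-ol
Product: 21 (2E,6E)-3,7-dimethyl-9-[(1S,6R)-1,2,6-trimethylcyclohex-2-en-1-yl]nona-2,6-dien-1-ol, via B-alkyl-9-BBN 20 (not isolated)
Conditions: 9-BBN (1.1 equiv), THF, 0 °C → rt; then 19 (1.2 equiv), PdCl2(dppf) (5 mol%), AsPh3, Cs2CO3, DMF/H2O, rt
Reagents that add atoms: none
Why: 9-BBN hydroborates the monosubstituted vinyl group at its terminal carbon in preference to the hindered trisubstituted ring alkene, and the primary alkylborane undergoes B-alkyl Suzuki–Miyaura coupling with the alkenyl iodide with retention, so its 6E geometry becomes the C3'=C4' E alkene.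

Step 14
Reactants: 21 (2E,6E)-3,7-dimethyl-9-[(1S,6R)-1,2,6-trimethylcyclohex-2-en-1-yl]nona-2,6-dien-1-ol
Product: 22 (5R,6S)-6-[(3E,7E)-9-bromo-3,7-dimethylnona-3,7-dien-1-yl]-1,5,6-trimethylcyclohex-1-ene
Conditions: CBr4, PPh3, CH2Cl2, −20 → 0 °C; used crude
Reagents that add atoms: carbon tetrabromide, BrC(Br)(Br)Br
Why: Appel bromination converts the primary allylic alcohol to the bromide by SN2 displacement of the oxyphosphonium group at low temperature, without allylic transposition or loss of the 2E geometry.

Step 15
Reactants: 23 hypotaurine, 2-aminoethane-1-sulfinic acid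
Product: 24 2-guanidinoethane-1-sulfinic acid (inner salt)
Conditions: 1H-pyrazole-1-carboxamidine·HCl, Na2CO3, H2O, rt, Ar
Reagents that add atoms: 1H-pyrazole-1-carboxamidine hydrochloride, Cl.NC(=N)n1cccn1
Why: Amidine transfer from the pyrazole carboxamidine to the primary amine (guanylation) proceeds in aqueous carbonate, the sulfinate being inert to this electrophile, and gives the guanidinium sulfinate inner salt.

Step 16
Reactants: 22 (5R,6S)-6-[(3E,7E)-9-bromo-3,7-dimethylnona-3,7-dien-1-yl]-1,5,6-trimethylcyclohex-1-ene; 24 2-guanidinoethane-1-sulfinic acid (inner salt)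
Product: 25 agelasidine C, 2-{2-[(2E,6E)-3,7-dimethyl-9-[(1S,6R)-1,2,6-trimethylcyclohex-2-en-1-yl]nona-2,6-dien-1-yl]sulfonylethyl}guanidine
Conditions: 24 (1.5 equiv), DMSO/THF/H2O, rt, Ar; then aq NaOH (1 equiv), 0 °C
Reagents that add atoms: none
Why: The soft sulfinate sulfur displaces the primary allylic bromide (sulfinate S-alkylation) to give the sulfone with the 2E alkene intact, the guanidine staying protected as its non-nucleophilic guanidinium ion until the basic work-up.

**Compound list**

1 | (E)-pent-3-en-2-one | C/C=C/C(C)=O | starting material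
2 | tert-butyldimethyl{[(3E)-penta-1,3-dien-2-yl]oxy}silane | C/C=C/C(=C)O[Si](C)(C)C(C)(C)C | intermediate
3 | tiglic aldehyde, (E)-2-methylbut-2-enal | C/C=C(\C)C=O | starting material
4 | (1S,2R,6R)-4-[(tert-butyldimethylsilyl)oxy]-1,2,6-trimethylcyclohex-3-ene-1-carbaldehyde (2-methyl cis to formyl; 1- and 6-methyls cis) | C[C@@H]1C=C(O[Si](C)(C)C(C)(C)C)C[C@@H](C)[C@]1(C)C=O | intermediate
5 | tert-butyl{[(3R,4S,5R)-4-ethenyl-3,4,5-trimethylcyclohex-1-en-1-yl]oxy}dimethylsilane | C[C@@H]1C=C(O[Si](C)(C)C(C)(C)C)C[C@@H](C)[C@]1(C)C=C | intermediate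
6 | (4S,5R)-4-ethenyl-3,4,5-trimethylcyclohex-2-en-1-one | CC1=CC(=O)C[C@@H](C)[C@]1(C)C=C | intermediate
7 | (1S,4S,5R)-4-ethenyl-3,4,5-trimethylcyclohex-2-en-1-ol (expected major carbinol epimer drawn; the 1R epimer is carried along) | CC1=C[C@@H](O)C[C@@H](C)[C@]1(C)C=C | intermediate
8 | (1S,4S,5R)-4-ethenyl-3,4,5-trimethylcyclohex-2-en-1-yl acetate (with its 1R epimer) | CC1=C[C@@H](OC(C)=O)C[C@@H](C)[C@]1(C)C=C | intermediate
9 | (5R,6S)-6-ethenyl-1,5,6-trimethylcyclohex-1-ene | CC1=CCC[C@@H](C)[C@]1(C)C=C | intermediate
10 | geranyl acetate, (2E)-3,7-dimethylocta-2,6-dien-1-yl acetate | CC(=O)OC/C=C(\C)CCC=C(C)C | starting material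
11 | (2E)-5-(3,3-dimethyloxiran-2-yl)-3-methylpent-2-en-1-yl acetate (racemic at the oxirane carbon) | CC(=O)OC/C=C(\C)CCC1OC1(C)C | intermediate
12 | (2E)-3-methyl-6-oxohex-2-en-1-yl acetate | CC(=O)OC/C=C(\C)CCC=O | intermediate
13 | (2E)-3-methylhept-2-en-6-yn-1-yl acetate | CC(=O)OC/C=C(\C)CCC#C | intermediate (not isolated; homologation before acetate cleavage)
14 | (4E)-6-hydroxy-4-methylhex-4-enal | OC/C=C(\C)CCC=O | intermediate (not isolated; acetate cleavage before homologation)
15 | (2E)-3-methylhept-2-en-6-yn-1-ol | OC/C=C(\C)CCC#C | intermediate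
16 | dilithium alkoxide–acetylide of 15 | [Li]OC/C=C(\C)CCC#C[Li] | intermediate (not isolated)
17 | (2E)-3-methyloct-2-en-6-yn-1-ol | OC/C=C(\C)CCC#CC | intermediate
18 | (2E,6E)-7-[chlorobis(cyclopentadienyl)zirconio]-3-methylocta-2,6-dien-1-yl oxide of chlorobis(cyclopentadienyl)zirconium (cyclopentadienyl rings drawn σ-bonded) | C/C(=C\CC/C(C)=C/CO[Zr](Cl)(C1C=CC=C1)C1C=CC=C1)[Zr](Cl)(C1C=CC=C1)C1C=CC=C1 | intermediate (not isolated)
19 | (2E,6E)-7-iodo-3-methylocta-2,6-dien-1-ol | OC/C=C(\C)CC/C=C(\C)I | intermediate
20 | 9-{2-[(1S,6R)-1,2,6-trimethylcyclohex-2-en-1-yl]ethyl}-9-borabicyclo[3.3.1]nonane | CC1=CCC[C@@H](C)[C@]1(C)CCB1C2CCCC1CCC2 | intermediate (not isolated)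
21 | (2E,6E)-3,7-dimethyl-9-[(1S,6R)-1,2,6-trimethylcyclohex-2-en-1-yl]nona-2,6-dien-1-ol | CC1=CCC[C@@H](C)[C@]1(C)CC/C(C)=C/CC/C(C)=C/CO | intermediate
22 | (5R,6S)-6-[(3E,7E)-9-bromo-3,7-dimethylnona-3,7-dien-1-yl]-1,5,6-trimethylcyclohex-1-ene | CC1=CCC[C@@H](C)[C@]1(C)CC/C(C)=C/CC/C(C)=C/CBr | intermediate
23 | hypotaurine, 2-aminoethane-1-sulfinic acid | NCCS(=O)O | starting material
24 | 2-guanidinoethane-1-sulfinic acid (inner salt; neutral form drawn) | NC(N)=NCCS(=O)O | intermediate
25 | agelasidine C | CC1=CCC[C@@H](C)[C@]1(C)CC/C(C)=C/CC/C(C)=C/CS(=O)(=O)CCN=C(N)N | target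

**Step count**

Total: 16 steps. Longest linear sequence: 10 steps (steps 1–7, 13, 14, 16).

**Steps most likely to fail**

Step 2. The doubly substituted enal may add too slowly, so that the acid catalyst desilylates or oligomerises the diene before cycloaddition, or one enal face may be shielded incompletely. The fallback makes the ring racemic and resolves it; it sets out from 2 and 3 and returns at 9. Diene 2 and aldehyde 3 are combined with stoichiometric, proton-free Me2AlCl (CH2Cl2, −78 → −20 °C) to give the racemic adduct F1. Steps 3, 4 and 5 are applied unchanged and should give the racemic vinyl silyl enol ether F2, the racemic enone F3 and the racemic allylic alcohol F4. In place of step 6, F4 is acylated with (1S)-camphanic chloride (Et3N, DMAP, CH2Cl2). The (1S,4S,5R)-camphanate F5 is separated by crystallisation or chromatography from the (1R,4R,5S)-camphanate F6 and from the esters of the minor carbinol epimers. F5 is then put through the conditions of step 7, the camphanate serving as the leaving group, and should give 9.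

Step 7. Hydride may be delivered to the more substituted allyl terminus (alkene transposition with a new C–H centre at C2), or the acetate may be cleaved reductively before ionisation. The fallback avoids an allyl–palladium intermediate; it sets out from enone 6 and returns at 9. Thioacetalisation (ethane-1,2-dithiol, BF3·OEt2, CH2Cl2, 0 °C), which leaves a conjugated alkene in place, gives the dithiolane (8S,9R)-8-ethenyl-7,8,9-trimethyl-1,4-dithiaspiro[4.5]dec-6-ene F7. Radical desulfurisation (Bu3SnH, AIBN, toluene, 110 °C) should then give 9, the intermediate allyl radical taking hydrogen at its less hindered secondary terminus.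

Step 16. The zwitterionic sulfinate and the lipophilic bromide may fail to share a phase, so that oxygen alkylation, allylic transposition or solvolysis competes with sulfur alkylation. The fallback installs the guanidine last; it sets out from 22 and 23 and returns at 25. Hypotaurine 23 is N-protected with N-(ethoxycarbonyl)phthalimide (Na2CO3, H2O) to give sodium 2-phthalimidoethanesulfinate F8, which dissolves in DMF. S-alkylation of F8 with bromide 22 gives the phthalimido sulfone F9. Hydrazinolysis (N2H4·H2O, EtOH, rt) frees the amino sulfone F10, which is guanylated with 1H-pyrazole-1-carboxamidine hydrochloride and iPr2NEt in DMF to give 25.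

**Further compounds**

F1 | step 2 | racemic adduct: 4 together with its antipode (antipode drawn) | C[C@H]1C=C(O[Si](C)(C)C(C)(C)C)C[C@H](C)[C@@]1(C)C=O
F2 | step 2 | racemic vinyl silyl enol ether: 5 together with its antipode (antipode drawn) | C[C@H]1C=C(O[Si](C)(C)C(C)(C)C)C[C@H](C)[C@@]1(C)C=C
F3 | step 2 | racemic enone: 6 together with its antipode (antipode drawn) | CC1=CC(=O)C[C@H](C)[C@@]1(C)C=C
F4 | step 2 | racemic allylic alcohol: 7 together with its antipode (antipode drawn) | CC1=C[C@H](O)C[C@H](C)[C@@]1(C)C=C
F5 | step 2 | (1S,4S,5R)-4-ethenyl-3,4,5-trimethylcyclohex-2-en-1-yl (1S,4R)-camphanate | CC1=C[C@@H](OC(=O)[C@@]23CC[C@@](C)(C(=O)O2)C3(C)C)C[C@@H](C)[C@]1(C)C=C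
F6 | step 2 | (1R,4R,5S)-4-ethenyl-3,4,5-trimethylcyclohex-2-en-1-yl (1S,4R)-camphanate (discarded) | CC1=C[C@H](OC(=O)[C@@]23CC[C@@](C)(C(=O)O2)C3(C)C)C[C@H](C)[C@@]1(C)C=C
F7 | step 7 | (8S,9R)-8-ethenyl-7,8,9-trimethyl-1,4-dithiaspiro[4.5]dec-6-ene | CC1=CC2(SCCS2)C[C@@H](C)[C@]1(C)C=C
F8 | step 16 | sodium 2-(1,3-dioxoisoindolin-2-yl)ethane-1-sulfinate | [Na+].[O-]S(=O)CCN1C(=O)c2ccccc2C1=O
F9 | step 16 | 2-{2-[(2E,6E)-3,7-dimethyl-9-[(1S,6R)-1,2,6-trimethylcyclohex-2-en-1-yl]nona-2,6-dien-1-yl]sulfonylethyl}isoindoline-1,3-dione | CC1=CCC[C@@H](C)[C@]1(C)CC/C(C)=C/CC/C(C)=C/CS(=O)(=O)CCN1C(=O)c2ccccc2C1=O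
F10 | step 16 | 2-{[(2E,6E)-3,7-dimethyl-9-[(1S,6R)-1,2,6-trimethylcyclohex-2-en-1-yl]nona-2,6-dien-1-yl]sulfonyl}ethan-1-amine | CC1=CCC[C@@H](C)[C@]1(C)CC/C(C)=C/CC/C(C)=C/CS(=O)(=O)CCN
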